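The quinone ring (C1–C6; C1=O, C2 decaprenyl, C3 methyl, C4=O, C5–H, C6–OMe) is cut on both flanks of its enol ether edge C5=C6, at C5–C4 and C6–C1. That polarised edge is methoxyacetylene. The C4–C3–C2–C1 chain is stored in strained 3-(chloromethyl)-4-methylcyclobutenone, whose ring fixes methyl against side chain. Heating both sets off a Danheiser benzannulation (4π opening, ketene/ynol ether [2+2], 4π opening, 6π closure) that inserts the alkyne into the C(=O)–CH= bond and gives one resorcinol monoether. Its free para C–H (C1) is then oxidised, and the benzylic chloride takes up a solanesol-derived (E)-vinylalane.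

Key step: step 3

Remark: the target has no stereocentre, so the stereochemical task is taken to be the single all-E isomer of its nine stereodefined trisubstituted alkenes. Compound 5 is racemic and its centre is erased in step 3.

Step 1
Reactants: 1 N,N-dimethylpropionamide; 2 propargyl chloride (3-chloroprop-1-yne)
Product: 5 (±)-3-(chloromethyl)-4-methylcyclobut-2-en-1-one, via methylketeniminium triflate 3 (not isolated), via cyclobuteniminium triflate 4 (not isolated)
Conditions: Tf2O, 2,4,6-collidine, excess 2, ClCH2CH2Cl, 0 °C to reflux; then H2O, rt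
Reagents that add atoms: water, O
Why: Ghosez keteniminium [2+2] cycloaddition: O-triflylation and elimination of the tertiary amide give the strongly electrophilic methylketeniminium ion, the terminal CH of the alkyne attacks its central carbon so that closure places chloromethyl on C3 and methyl on C4, and hydrolysis of the cyclobuteniminium salt frees the enone.

Step 2
Reactants: 6 chloroacetaldehyde dimethyl acetal
Product: 8 methoxyacetylene (kept as a cold toluene solution), via sodium methoxyacetylide 7 (not isolated)
Conditions: NaNH2 (3 equiv), liq. NH3, −33 °C; NH3 evaporated; cold sat. aq NaCl, −20 °C; distilled into PhMe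
Reagents that add atoms: none
Why: The classical alkoxyacetylene synthesis by double base-induced β-elimination (MeOH, then HCl) from a chloroacetal, in which the third equivalent of amide holds the product as its acetylide until the cold aqueous quench.

Step 3
Reactants: 5 (±)-3-(chloromethyl)-4-methylcyclobut-2-en-1-one; 8 methoxyacetylene
Product: 13 3-(chloromethyl)-5-methoxy-2-methylphenol, via vinylketene 9 (not isolated), via 4-alkenyl-3-methoxycyclobutenone 10 (not isolated), via dienylketene 11 (not isolated), via cyclohexadienone 12 (not isolated)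
Conditions: 8 (3 equiv), PhMe, sealed tube, 80 °C then 120 °C
Reagents that add atoms: none
Why: Danheiser benzannulation: reversible thermal 4π electrocyclic opening of 5 (methyl rotating outward) gives vinylketene 9, and its ketene C=C adds the ynol ether in a regiospecific [2+2] cycloaddition in which the nucleophilic CH terminus of 8 bonds to the ketene carbonyl carbon and the C(OMe) terminus to the former C2 of 5, giving 10. A second 4π opening gives dienylketene 11, which closes the six-membered ring by disrotatory 6π electrocyclisation (ketene carbon onto the CH(CH3) terminus, which restores the bond opened at the start), and 12 tautomerises to 13, so the net result is insertion of the two alkyne carbons into the C1–C2 bond of 5. The closest known reaction type is the thermal annulation of cyclobutenones with alkoxyacetylenes to 3-alkoxyphenols. No stereocentre remains: the racemic C4 of 5 and the transient centres of 10 and 12 are erased on aromatisation. Regioselectivity is needed and is secured twice, by the matched polarity of ketene and ynol ether (OMe ends meta to OH) and by the four-membered ring, which already holds methyl on C4 and chloromethyl on C3; chemoselectivity for 8 over ketene dimerisation or acylation of 13 is secured by excess 8, which has no β-hydrogen for retro-ene decay and so tolerates the heat. In 13 the chloromethyl group is meta to both oxygen substituents, so ionisation to a quinone methide is not available.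

Step 4
Reactants: 13 3-(chloromethyl)-5-methoxy-2-methylphenol
Product: 14 2-(chloromethyl)-6-methoxy-3-methyl-1,4-benzoquinone
Conditions: (KSO3)2NO (2.2 equiv), KH2PO4 buffer, acetone/H2O, rt
Reagents that add atoms: potassium nitrosodisulfonate (Fremy's salt), [K+].[K+].[O-]S(=O)(=O)N([O])S(=O)(=O)[O-]
Why: Teuber oxidation: two equivalents of the nitroxyl radical turn a phenol with a free para position into the p-quinone (H abstraction, radical coupling at the para carbon, loss of imidodisulfonate), and the unactivated benzylic chloride should survive the buffered medium.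

Step 5
Reactants: 15 solanesol (all-E nonaprenol)
Product: 16 (all-E)-solanesyl chloride
Conditions: PCl3, DMF, 0 °C to rt
Reagents that add atoms: phosphorus trichloride, ClP(Cl)Cl
Why: Chlorination of the primary allylic alcohol with the Vilsmeier-type PCl3/DMF reagent proceeds by SN2 displacement at C1, so neither allylic transposition nor erosion of the eight (E)-alkenes inherited from solanesol is expected.

Step 6
Reactants: 16 (all-E)-solanesyl chloride; 17 1-(trimethylsilyl)propyne
Product: 20 3-[(all-E)-solanesyl]prop-1-yne, via 3-lithio-1-(trimethylsilyl)propyne 18 (not isolated), via silylated alkyne 19 (not isolated)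
Conditions: 17, n-BuLi, THF, −20 °C; 16, −20 °C to rt; then NaOEt, EtOH, 60 °C
Reagents that add atoms: none
Why: Propargylic lithiation of the silyl-capped propyne and SN2 alkylation at the primary allylic chloride add the three-carbon unit (the silyl group blocks the acetylenic terminus and disfavours allenyl coupling), and ethoxide-mediated protodesilylation in the same pot frees the terminal alkyne.

Step 7
Reactants: 20 3-[(all-E)-solanesyl]prop-1-yne; 14 2-(chloromethyl)-6-methoxy-3-methyl-1,4-benzoquinone
Product: 22 2-[(all-E)-decaprenyl]-6-methoxy-3-methyl-1,4-benzoquinone (target), via (E)-alkenyldimethylalane 21 (not isolated)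
Conditions: Me3Al, Cp2ZrCl2 (cat.), ClCH2CH2Cl, 0 °C to rt; volatiles and excess Me3Al removed in vacuo; then 14, NiCl2(PPh3)2/n-BuLi (cat. Ni(0)), THF, −20 °C to rt
Reagents that add atoms: trimethylaluminium, C[Al](C)C
Why: Negishi zirconium-catalysed methylalumination adds Me and Al syn across the terminal alkyne with Al at the terminus, which sets the ninth (E)-trisubstituted alkene, and the nickel(0)-catalysed alkenylalane/benzylic chloride cross-coupling, a reaction type established for chloromethyl p-quinones, then joins 21 to 14 with retention of alkene geometry.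

Compound list
1 | N,N-dimethylpropionamide | CCC(=O)N(C)C | starting material
2 | propargyl chloride (3-chloroprop-1-yne) | C#CCCl | starting material
3 | N,N-dimethyl(prop-1-en-1-ylidene)ammonium triflate (methylketeniminium triflate) | CC=C=[N+](C)C.[O-]S(=O)(=O)C(F)(F)F | intermediate
4 | (±)-[3-(chloromethyl)-4-methylcyclobut-2-en-1-ylidene]dimethylammonium triflate | C[N+](C)=C1C=C(CCl)C1C.[O-]S(=O)(=O)C(F)(F)F | intermediate
5 | (±)-3-(chloromethyl)-4-methylcyclobut-2-en-1-one | CC1C(=O)C=C1CCl | intermediate
6 | chloroacetaldehyde dimethyl acetal (2-chloro-1,1-dimethoxyethane) | COC(CCl)OC | starting material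
7 | sodium methoxyacetylide | [Na+].[C-]#COC | intermediate
8 | methoxyacetylene | C#COC | intermediate
9 | (Z)-3-(chloromethyl)penta-1,3-dien-1-one (vinylketene) | O=C=C/C(CCl)=C/C | intermediate
10 | (±)-4-[(Z)-1-chlorobut-2-en-2-yl]-3-methoxycyclobut-2-en-1-one | COC1=CC(=O)C1/C(CCl)=C/C | intermediate
11 | (3E,5Z)-5-(chloromethyl)-3-methoxyhepta-1,3,5-trien-1-one (dienylketene) | O=C=C/C(OC)=C\C(CCl)=C\C | intermediate
12 | (±)-5-(chloromethyl)-3-methoxy-6-methylcyclohexa-2,4-dien-1-one | CC1C(=O)C=C(OC)C=C1CCl | intermediate
13 | 3-(chloromethyl)-5-methoxy-2-methylphenol | Cc1c(O)cc(OC)cc1CCl | intermediate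
14 | 2-(chloromethyl)-6-methoxy-3-methyl-1,4-benzoquinone | COC1=CC(=O)C(C)=C(CCl)C1=O | intermediate
15 | solanesol (all-E nonaprenol) | OC/C=C(\C)CC/C=C(\C)CC/C=C(\C)CC/C=C(\C)CC/C=C(\C)CC/C=C(\C)CC/C=C(\C)CC/C=C(\C)CCC=C(C)C | starting material
16 | (all-E)-solanesyl chloride | ClC/C=C(\C)CC/C=C(\C)CC/C=C(\C)CC/C=C(\C)CC/C=C(\C)CC/C=C(\C)CC/C=C(\C)CC/C=C(\C)CCC=C(C)C | intermediate
17 | 1-(trimethylsilyl)propyne | CC#C[Si](C)(C)C | starting material
18 | 3-lithio-1-(trimethylsilyl)propyne | [Li]CC#C[Si](C)(C)C | intermediate
19 | 1-(trimethylsilyl)-3-[(all-E)-solanesyl]prop-1-yne | C[Si](C)(C)C#CCC/C=C(\C)CC/C=C(\C)CC/C=C(\C)CC/C=C(\C)CC/C=C(\C)CC/C=C(\C)CC/C=C(\C)CC/C=C(\C)CCC=C(C)C | intermediate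
20 | 3-[(all-E)-solanesyl]prop-1-yne | C#CCC/C=C(\C)CC/C=C(\C)CC/C=C(\C)CC/C=C(\C)CC/C=C(\C)CC/C=C(\C)CC/C=C(\C)CC/C=C(\C)CCC=C(C)C | intermediate
21 | dimethyl[(1E)-2-methyl-3-((all-E)-solanesyl)prop-1-en-1-yl]alane | C[Al](C)/C=C(\C)CC/C=C(\C)CC/C=C(\C)CC/C=C(\C)CC/C=C(\C)CC/C=C(\C)CC/C=C(\C)CC/C=C(\C)CC/C=C(\C)CCC=C(C)C | intermediate
22 | 2-[(all-E)-decaprenyl]-6-methoxy-3-methyl-1,4-benzoquinone | COC1=CC(=O)C(C)=C(C/C=C(\C)CC/C=C(\C)CC/C=C(\C)CC/C=C(\C)CC/C=C(\C)CC/C=C(\C)CC/C=C(\C)CC/C=C(\C)CC/C=C(\C)CCC=C(C)C)C1=O | target

Total step count: 7. Longest linear sequence: 4 steps (1, 3, 4, 7; the branch 2, 3, 4, 7 is equally long, and the chain branch 5, 6, 7 has 3).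

Steps most likely to fail

(a) Step 3. During the long heating the allylic C–Cl bond may ionise or be displaced. Vinylketene may also be drained by acylation of phenol already formed, and this loss cannot be repaired by saponification while the chloride is present. The fallback carries the benzylic carbon as an ester and installs the chloride only after the ring is built.
- It sets out from 1, whose keteniminium cycloaddition is run with propargyl acetate to give (±)-3-(acetoxymethyl)-4-methylcyclobut-2-en-1-one F1.
- Annulation of F1 with 8 should give 3-hydroxy-5-methoxy-2-methylbenzyl acetate F2.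
- KOH in MeOH cleaves the acetate together with any aryl ester by-product to give 3-(hydroxymethyl)-5-methoxy-2-methylphenol F3.
- SOCl2 in CH2Cl2 converts the benzylic alcohol selectively, and the sequence comes back to the route at 13.

(b) Step 1. The alkyne is inductively deactivated by chlorine and may trap the short-lived monosubstituted keteniminium ion too slowly. Self-condensation of the ion and N-alkylation of the base would then take over. The fallback builds the four-membered ring from an activated alkyne and adds the chloromethyl carbon afterwards as a nucleophile.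
- It sets out from 8. Propionyl chloride and Et3N in Et2O generate methylketene F4, which undergoes ketene/ynol ether [2+2] cycloaddition with 8 to give (±)-3-methoxy-4-methylcyclobut-2-en-1-one F5.
- Chloromethyllithium F6 (from ClCH2I and MeLi·LiBr, THF, −78 °C, in the presence of F5) adds 1,2 to give 1-(chloromethyl)-3-methoxy-4-methylcyclobut-2-en-1-ol F7.
- Dilute HCl hydrolyses the enol ether and eliminates water (Stork–Danheiser-type carbonyl transposition), and the sequence comes back at 5.
- In a four-membered ring C4 is bonded to both C1 and C3, so the transposition leaves methyl next to the chloromethyl-bearing carbon as required.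

(c) Step 7. Unlike fully substituted chloromethyl quinones, 14 has a free ring C–H and a vinylogous ester. Conjugate attack of the alane, displacement of methoxide, or reduction of the quinone by low-valent nickel may therefore compete with the benzylic coupling. The fallback couples at the arene oxidation level and forms the quinone last.
- It sets out from 13, which is silylated (TBSCl, imidazole, DMF) to tert-butyl[3-(chloromethyl)-5-methoxy-2-methylphenoxy]dimethylsilane F8.
- Nickel(0)-catalysed coupling of F8 with 21 should give tert-butyl{3-[(all-E)-decaprenyl]-5-methoxy-2-methylphenoxy}dimethylsilane F9.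
- TBAF in THF frees 3-[(all-E)-decaprenyl]-5-methoxy-2-methylphenol F10.
- Teuber oxidation of F10 (Fremy's salt, or Co(salen)/O2) comes back at 22.

Further compounds
F1 | step 3 | (±)-3-(acetoxymethyl)-4-methylcyclobut-2-en-1-one | CC(=O)OCC1=CC(=O)C1C
F2 | step 3 | 3-hydroxy-5-methoxy-2-methylbenzyl acetate | CC(=O)OCc1cc(OC)cc(O)c1C
F3 | step 3 | 3-(hydroxymethyl)-5-methoxy-2-methylphenol | OCc1cc(OC)cc(O)c1C
F4 | step 1 | methylketene | CC=C=O
F5 | step 1 | (±)-3-methoxy-4-methylcyclobut-2-en-1-one | COC1=CC(=O)C1C
F6 | step 1 | chloromethyllithium | [Li]CCl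
F7 | step 1 | 1-(chloromethyl)-3-methoxy-4-methylcyclobut-2-en-1-ol (mixture of diastereomers) | COC1=CC(O)(CCl)C1C
F8 | step 7 | tert-butyl[3-(chloromethyl)-5-methoxy-2-methylphenoxy]dimethylsilane | COc1cc(O[Si](C)(C)C(C)(C)C)c(C)c(CCl)c1
F9 | step 7 | tert-butyl{3-[(all-E)-decaprenyl]-5-methoxy-2-methylphenoxy}dimethylsilane | COc1cc(O[Si](C)(C)C(C)(C)C)c(C)c(C/C=C(\C)CC/C=C(\C)CC/C=C(\C)CC/C=C(\C)CC/C=C(\C)CC/C=C(\C)CC/C=C(\C)CC/C=C(\C)CC/C=C(\C)CCC=C(C)C)c1
F10 | step 7 | 3-[(all-E)-decaprenyl]-5-methoxy-2-methylphenol | COc1cc(O)c(C)c(C/C=C(\C)CC/C=C(\C)CC/C=C(\C)CC/C=C(\C)CC/C=C(\C)CC/C=C(\C)CC/C=C(\C)CC/C=C(\C)CC/C=C(\C)CCC=C(C)C)c1
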